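Retrosynthetic overview
1. Feature: in the piperidine ring (N1, C2 with methyl, C3 with hydroxyl, C4, C5, C6 with the chain C1'–C16') the bonds C6–N1 and C3–O sit at the two ends of the unit C3–C4–C5–C6. Their relative configuration is the one left by adding an N=O unit to one face of an E,E-diene.
2. Last ring (piperidine): N1–C2, formed by hydrogenolysis of an N–O bond and SN2 attack of the freed C6 amine on a (2S)-mesylate with inversion.
3. First ring (temporary 3,6-dihydro-1,2-oxazine): C6–N and C3–O, formed by hetero-Diels–Alder addition of tert-butyl nitrosoformate to a (2S,3E,5E)-dienol with a free C2 hydroxyl.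
4. Dienol: C4–C5 by Stille coupling (E-stannane from (S)-but-3-yn-2-ol); C1'–C6 by B-alkyl Suzuki–Miyaura coupling with (E)-(2-bromovinyl)trimethylsilane.
5. Chain: C3'–C4' by Brown allylation (sets C4'); C13'–C14' by Grignard opening of (S)-propylene oxide (brings C15').
Key step: step 10

Remark: read from the SMILES, the target is (2R,3S,6S)-6-[(4S,15S)-4,15-dihydroxyhexadecyl]-2-methylpiperidin-3-ol (2,6-cis, 2,3-trans). The piperidine locants C2–C6 and chain locants C1'–C16' are used for all intermediates, and TBS = tert-butyldimethylsilyl.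

Step 1
Reactants: 1 11-bromoundec-1-ene; 2 (S)-propylene oxide
Product: 4 (2S)-tetradec-13-en-2-ol, via undec-10-enylmagnesium bromide 3 (not isolated)
Conditions: Mg, THF, rt to 40 °C; then CuBr·SMe2 (10 mol %), 2, −30 to 0 °C; H2O
Reagents that add atoms: magnesium, [Mg] (ends in 3, not in 4)
Why: Copper-catalysed opening of a terminal epoxide by a primary Grignard reagent takes place at the unsubstituted carbon, so the stereocentre of 2 is carried over untouched as (15'S).

Step 2
Reactants: 4 (2S)-tetradec-13-en-2-ol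
Product: 5 tert-butyl(dimethyl)[(2S)-tetradec-13-en-2-yloxy]silane
Conditions: TBSCl, imidazole, DMF, rt
Reagents that add atoms: tert-butyldimethylsilyl chloride, CC(C)(C)[Si](C)(C)Cl
Why: Imidazole-promoted silylation masks the C15' hydroxyl against the borane, organometallic and sulfonylation steps that follow.

Step 3
Reactants: 5 tert-butyl(dimethyl)[(2S)-tetradec-13-en-2-yloxy]silane
Product: 7 (12S)-12-[(tert-butyldimethylsilyl)oxy]tridecanal, via secondary ozonide 6 (not isolated)
Conditions: O3, CH2Cl2, −78 °C; then PPh3, −78 °C to rt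
Reagents that add atoms: ozone, [O-][O+]=O
Why: Ozonolysis with reductive work-up cuts the terminal alkene to the C4' aldehyde with loss of one carbon and leaves the silyl ether alone.

Step 4
Reactants: 7 (12S)-12-[(tert-butyldimethylsilyl)oxy]tridecanal; 8 (−)-B-allyldiisopinocampheylborane, the reagent of the (−)-α-pinene series (purchased as a solution in pentane)
Product: 10 (4S,15S)-15-[(tert-butyldimethylsilyl)oxy]hexadec-1-en-4-ol, via homoallyl diisopinocampheylborinate 9 (not isolated)
Conditions: 8, Et2O, −100 to −78 °C; then 3 M NaOH, 30% H2O2, 0 °C to rt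
Reagents that add atoms: none
Why: Brown asymmetric allylboration runs through a closed chair-like six-membered transition state, and the reagent of the (−)-α-pinene series is known to give (S)-homoallylic alcohols from unbranched aliphatic aldehydes, which sets C4'.

Step 5
Reactants: 10 (4S,15S)-15-[(tert-butyldimethylsilyl)oxy]hexadec-1-en-4-ol
Product: 11 (4S,15S)-4,15-bis[(tert-butyldimethylsilyl)oxy]hexadec-1-ene
Conditions: TBSCl, imidazole, DMF, rt to 40 °C
Reagents that add atoms: tert-butyldimethylsilyl chloride, CC(C)(C)[Si](C)(C)Cl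
Why: The same silylation protects the C4' hydroxyl, so that later the C2 hydroxyl is the only free one in the molecule.

Step 6
Reactants: 11 (4S,15S)-4,15-bis[(tert-butyldimethylsilyl)oxy]hexadec-1-ene; 12 (E)-(2-bromoethenyl)trimethylsilane
Product: 14 [(1E,6S,17S)-6,17-bis[(tert-butyldimethylsilyl)oxy]octadec-1-en-1-yl]trimethylsilane, via B-alkyl-9-BBN 13 (not isolated)
Conditions: 9-BBN-H, THF, 0 °C to rt; then 12, PdCl2(dppf)·CH2Cl2 (5 mol %), 3 M aq NaOH, THF, 60 °C
Reagents that add atoms: 9-borabicyclo[3.3.1]nonane, B1C2CCCC1CCC2 (ends in 13, not in 14)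
Why: Anti-Markovnikov hydroboration of the monosubstituted alkene followed by B-alkyl Suzuki–Miyaura coupling joins C1' to C6 with retention of the E geometry of the bromoalkene.

Step 7
Reactants: 14 [(1E,6S,17S)-6,17-bis[(tert-butyldimethylsilyl)oxy]octadec-1-en-1-yl]trimethylsilane
Product: 15 (1E,6S,17S)-6,17-bis[(tert-butyldimethylsilyl)oxy]-1-iodooctadec-1-ene
Conditions: NIS, MeCN/CH2Cl2, 0 °C to rt, dark; aq Na2S2O3
Reagents that add atoms: N-iodosuccinimide, O=C1CCC(=O)N1I
Why: Electrophilic ipso-iododesilylation of an isolated E-alkenylsilane (β-silyl cation, then loss of silicon) is known to proceed in acetonitrile with retention of alkene geometry and to spare silyl ethers.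

Step 8
Reactants: 16 (S)-but-3-yn-2-ol
Product: 17 (2S,3E)-4-(tributylstannyl)but-3-en-2-ol
Conditions: Bu3SnH, Pd2(dba)3 (0.5 mol %), Cy3P·HBF4 (2 mol %), iPr2NEt (4 mol %), CH2Cl2, 0 °C
Reagents that add atoms: tributyltin hydride, CCCC[SnH](CCCC)CCCC
Why: Palladium-catalysed hydrostannation is a syn addition, and the bulky phosphine steers tin to the terminal carbon, which gives the E-alkenylstannane without touching the carbinol centre.

Step 9
Reactants: 15 (1E,6S,17S)-6,17-bis[(tert-butyldimethylsilyl)oxy]-1-iodooctadec-1-ene; 17 (2S,3E)-4-(tributylstannyl)but-3-en-2-ol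
Product: 18 (2S,3E,5E,10S,21S)-10,21-bis[(tert-butyldimethylsilyl)oxy]docosa-3,5-dien-2-ol
Conditions: PdCl2(MeCN)2 (5 mol %), DMF/THF, rt, dark
Reagents that add atoms: none
Why: Stille coupling of an E-iodoalkene with an E-alkenylstannane forms the C4–C5 bond with retention at both partners and tolerates the free allylic hydroxyl.

Step 10
Reactants: 18 (2S,3E,5E,10S,21S)-10,21-bis[(tert-butyldimethylsilyl)oxy]docosa-3,5-dien-2-ol; 19 tert-butyl N-hydroxycarbamate
Product: 21 tert-butyl (3S,6S)-3-[(4S,15S)-4,15-bis[(tert-butyldimethylsilyl)oxy]hexadecyl]-6-[(1S)-1-hydroxyethyl]-3,6-dihydro-2H-1,2-oxazine-2-carboxylate, via tert-butyl nitrosoformate 20 (not isolated)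
Conditions: 19, Bu4NIO4 (added in portions), CH2Cl2, −20 to 0 °C; chromatography
Reagents that add atoms: none
Why: Periodate oxidises 19 to the transient nitrosoformate 20, which adds across C3 and C6 of the s-cis diene in a concerted, asynchronous [4+2] cycloaddition, the acylnitroso hetero-Diels–Alder reaction that is well known for acyclic 1,4-disubstituted dienes such as sorbic acid derivatives. The one new ring, the 3,6-dihydro-1,2-oxazine, is closed by this intermolecular cycloaddition, with C6–N and C3–O formed on the same diene face. Because the addition is suprafacial and both alkenes are E, the C6 chain and the C3 hydroxyethyl group must end up cis, so C6 is fixed relative to C3 by the diene geometry alone. C3 is set relative to the resident (2S) carbinol by the choice of diene face: with C2–H in the diene plane facing C4–H (least allylic strain) the hydroxyl covers one face and the methyl the other, and an O–H···O hydrogen bond to the nitroso oxygen in CH2Cl2 should draw 20 to the hydroxyl face, which leads to (2S,3S,6S) in piperidine locants. The orientation needed (N to C6, O to C3) rests on the bulky N-Boc end avoiding the branched, inductively electron-poor C2 side, as it avoids the substituted terminus of sorbic acid derivatives, and on the same hydrogen bond. Both selectivities should be only moderate because allylic strain in an E-alkene is weak, so 21 is to be freed from its regio- and diastereoisomers by chromatography.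

Step 11
Reactants: 21 N-Boc dihydrooxazine alcohol
Product: 22 tert-butyl (3S,6S)-3-[(4S,15S)-4,15-bis[(tert-butyldimethylsilyl)oxy]hexadecyl]-6-[(1S)-1-(methylsulfonyloxy)ethyl]-3,6-dihydro-2H-1,2-oxazine-2-carboxylate
Conditions: MsCl, Et3N, CH2Cl2, 0 °C
Reagents that add atoms: methanesulfonyl chloride, CS(=O)(=O)Cl
Why: Sulfonylation of the only free hydroxyl turns the C2 oxygen into a leaving group without breaking the C2–O bond, so C2 stays (S) while the C3 oxygen is still held in the N–O bond.

Step 12
Reactants: 22 N-Boc dihydrooxazine mesylate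
Product: 23 (1S)-1-{(3S,6S)-3-[(4S,15S)-4,15-dihydroxyhexadecyl]-3,6-dihydro-2H-1,2-oxazin-6-yl}ethyl methanesulfonate hydrochloride
Conditions: 3 M HCl in MeOH, CH2Cl2, 0 °C to rt; evaporate
Reagents that add atoms: hydrogen chloride, Cl
Why: Acidolysis of the tert-butyl carbamate and acid-catalysed methanolysis of both silyl ethers occur in one operation, whereas the dihydrooxazine ring and the secondary mesylate, deactivated towards ionisation by the neighbouring C3 oxygen, are stable to acid.

Step 13
Reactants: 23 dihydrooxazine mesylate hydrochloride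
Product: 26 (2R,3S,6S)-6-[(4S,15S)-4,15-dihydroxyhexadecyl]-2-methylpiperidin-3-ol, via oxazinane hydrochloride 24 (not isolated), via amino mesylate hydrochloride 25 (not isolated)
Conditions: H2 (1 atm), 10% Pd/C, MeOH, rt; filter; then Et3N (3 equiv), MeOH, 50 °C
Reagents that add atoms: none
Why: Catalytic hydrogenation saturates C4=C5 and cleaves the weak N–O bond, and the C6 amine set free by the mild base then displaces the C2 mesylate in a 6-exo-tet SN2 ring closure with inversion, so that (2S)-O becomes (2R)-N and all three ring substituents end up equatorial.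

Compound list
1 | 11-bromoundec-1-ene | C=CCCCCCCCCCBr | starting material
2 | (S)-propylene oxide | C[C@H]1CO1 | starting material
3 | undec-10-enylmagnesium bromide | C=CCCCCCCCCC[Mg]Br | intermediate
4 | (2S)-tetradec-13-en-2-ol | C[C@H](O)CCCCCCCCCCC=C | intermediate
5 | tert-butyl(dimethyl)[(2S)-tetradec-13-en-2-yloxy]silane | C[C@H](O[Si](C)(C)C(C)(C)C)CCCCCCCCCCC=C | intermediate
6 | 3-[(11S)-11-[(tert-butyldimethylsilyl)oxy]dodecyl]-1,2,4-trioxolane (secondary ozonide, both ring epimers) | C[C@H](O[Si](C)(C)C(C)(C)C)CCCCCCCCCCC1OCOO1 | intermediate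
7 | (12S)-12-[(tert-butyldimethylsilyl)oxy]tridecanal | C[C@H](O[Si](C)(C)C(C)(C)C)CCCCCCCCCCC=O | intermediate
8 | (−)-B-allyldiisopinocampheylborane, (−)-α-pinene series | C=CCB([C@H]1C[C@H]2C[C@@H]([C@@H]1C)C2(C)C)[C@H]1C[C@H]2C[C@@H]([C@@H]1C)C2(C)C | starting material
9 | (4S,15S)-15-[(tert-butyldimethylsilyl)oxy]hexadec-1-en-4-yl diisopinocampheylborinate | C[C@H](O[Si](C)(C)C(C)(C)C)CCCCCCCCCC[C@H](OB([C@H]1C[C@H]2C[C@@H]([C@@H]1C)C2(C)C)[C@H]1C[C@H]2C[C@@H]([C@@H]1C)C2(C)C)CC=C | intermediate
10 | (4S,15S)-15-[(tert-butyldimethylsilyl)oxy]hexadec-1-en-4-ol | C[C@H](O[Si](C)(C)C(C)(C)C)CCCCCCCCCC[C@H](O)CC=C | intermediate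
11 | (4S,15S)-4,15-bis[(tert-butyldimethylsilyl)oxy]hexadec-1-ene | C[C@H](O[Si](C)(C)C(C)(C)C)CCCCCCCCCC[C@H](O[Si](C)(C)C(C)(C)C)CC=C | intermediate
12 | (E)-(2-bromoethenyl)trimethylsilane | C[Si](C)(C)/C=C/Br | starting material
13 | 9-[(4R,15S)-4,15-bis[(tert-butyldimethylsilyl)oxy]hexadecyl]-9-borabicyclo[3.3.1]nonane | C[C@H](O[Si](C)(C)C(C)(C)C)CCCCCCCCCC[C@H](O[Si](C)(C)C(C)(C)C)CCCB1C2CCCC1CCC2 | intermediate
14 | [(1E,6S,17S)-6,17-bis[(tert-butyldimethylsilyl)oxy]octadec-1-en-1-yl]trimethylsilane | C[C@H](O[Si](C)(C)C(C)(C)C)CCCCCCCCCC[C@H](O[Si](C)(C)C(C)(C)C)CCC/C=C/[Si](C)(C)C | intermediate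
15 | (1E,6S,17S)-6,17-bis[(tert-butyldimethylsilyl)oxy]-1-iodooctadec-1-ene | C[C@H](O[Si](C)(C)C(C)(C)C)CCCCCCCCCC[C@H](O[Si](C)(C)C(C)(C)C)CCC/C=C/I | intermediate
16 | (S)-but-3-yn-2-ol | C#C[C@H](C)O | starting material
17 | (2S,3E)-4-(tributylstannyl)but-3-en-2-ol | C[C@H](O)/C=C/[Sn](CCCC)(CCCC)CCCC | intermediate
18 | (2S,3E,5E,10S,21S)-10,21-bis[(tert-butyldimethylsilyl)oxy]docosa-3,5-dien-2-ol | C[C@H](O[Si](C)(C)C(C)(C)C)CCCCCCCCCC[C@H](O[Si](C)(C)C(C)(C)C)CCC/C=C/C=C/[C@H](C)O | intermediate
19 | tert-butyl N-hydroxycarbamate | CC(C)(C)OC(=O)NO | starting material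
20 | tert-butyl nitrosoformate | CC(C)(C)OC(=O)N=O | intermediate
21 | tert-butyl (3S,6S)-3-[(4S,15S)-4,15-bis[(tert-butyldimethylsilyl)oxy]hexadecyl]-6-[(1S)-1-hydroxyethyl]-3,6-dihydro-2H-1,2-oxazine-2-carboxylate | C[C@H](O[Si](C)(C)C(C)(C)C)CCCCCCCCCC[C@H](O[Si](C)(C)C(C)(C)C)CCC[C@H]1C=C[C@H](ON1C(=O)OC(C)(C)C)[C@H](C)O | intermediate
22 | methanesulfonate of 21 at the C2 hydroxyl, (1S)-1-(methylsulfonyloxy)ethyl side chain | C[C@H](O[Si](C)(C)C(C)(C)C)CCCCCCCCCC[C@H](O[Si](C)(C)C(C)(C)C)CCC[C@H]1C=C[C@H](ON1C(=O)OC(C)(C)C)[C@H](C)OS(C)(=O)=O | intermediate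
23 | (1S)-1-{(3S,6S)-3-[(4S,15S)-4,15-dihydroxyhexadecyl]-3,6-dihydro-2H-1,2-oxazin-6-yl}ethyl methanesulfonate hydrochloride | C[C@H](O)CCCCCCCCCC[C@H](O)CCC[C@H]1C=C[C@H](ON1)[C@H](C)OS(C)(=O)=O.Cl | intermediate
24 | (1S)-1-{(3S,6S)-3-[(4S,15S)-4,15-dihydroxyhexadecyl]-1,2-oxazinan-6-yl}ethyl methanesulfonate hydrochloride | C[C@H](O)CCCCCCCCCC[C@H](O)CCC[C@H]1CC[C@H](ON1)[C@H](C)OS(C)(=O)=O.Cl | intermediate
25 | (2S,3S,6S,10S,21S)-6-amino-3,10,21-trihydroxydocosan-2-yl methanesulfonate hydrochloride | C[C@H](O)CCCCCCCCCC[C@H](O)CCC[C@H](N)CC[C@H](O)[C@H](C)OS(C)(=O)=O.Cl | intermediate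
26 | (2R,3S,6S)-6-[(4S,15S)-4,15-dihydroxyhexadecyl]-2-methylpiperidin-3-ol | C[C@H](O)CCCCCCCCCC[C@H](O)CCC[C@H]1CC[C@H](O)[C@@H](C)N1 | target

Total step count: 13. Longest linear sequence: 12 steps (steps 1–7 and 9–13, from 1); step 8 is the one-step side branch.

Steps most likely to fail

First, step 10.
- **What may go wrong:** The nitrosoformate is so reactive that it may discriminate poorly between the two diene faces, and to a lesser degree between the two orientations. That would cost material and burden the separation.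
- **Fallback:** The dienophile class is changed from an acylnitroso compound to a slow α-chloronitroso compound. The fallback sets out from 18 and comes back at 21.
- **Sequence:** Cyclohexanone oxime and tBuOCl give 1-chloro-1-nitrosocyclohexane F1. This is left with 18 in CHCl3 containing a little moist EtOH at −20 to 0 °C. The first-formed N-(1-chlorocyclohexyl)dihydrooxazine F2 is solvolysed as it forms to the N-unsubstituted dihydrooxazine hydrochloride F3. Boc2O with Et3N then gives 21.
- **Why it should help:** The later transition state and the tertiary alkyl group on nitrogen should make the cycloaddition more sensitive both to the branched C2 terminus and to the allylic stereocentre. Reagents of this class are known to add to sorbic acid derivatives with nitrogen at the less hindered, methyl-bearing terminus. The salt also opens the way to purification by crystallisation.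

Second, step 13.
- **What may go wrong:** Once the N–O bond is cleaved, 3-exo-tet attack of the neighbouring C3 hydroxyl on C2 may compete with the 6-exo-tet attack of the C6 amine. Opening of the resulting oxirane by the amine would then contract the ring or return C2 with the wrong configuration.
- **Fallback:** Substitution at C2 is replaced by reductive amination. The fallback sets out from 21 and comes back at 26.
- **Sequence:** Brief hydrogenation (H2, Pd/C, EtOAc), which leaves the N-acylated N–O bond intact, gives the saturated N-Boc oxazinane alcohol F4. Dess–Martin periodinane gives the methyl ketone F5. HCl in MeOH followed by NaHCO3 gives the N-unsubstituted oxazinane keto diol F6. H2 over Pd/C in MeOH cleaves the N–O bond to the open-chain amino hydroxy ketone F7, which condenses to the cyclic imine F8. The imine is hydrogenated in the same flask from the face opposite the C6 chain.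
- **Why it should help:** This is the usual course for 2,6-disubstituted tetrahydropyridines, so the 2,6-cis piperidine 26 should result with C3 untouched.

Third, step 4.
- **What may go wrong:** Incomplete enantioface selection in the allylboration would leave the C4' epimer. It differs only at a centre remote from all others and would be carried through the route without any chance of separation.
- **Fallback:** Carbonyl allylation is replaced by kinetic resolution of an epoxide. The fallback sets out from 5 and comes back at 10, and the ozonolysis is dropped as well because the terminal carbon of 5 is kept as C3'.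
- **Sequence:** mCPBA in CH2Cl2 gives the terminal epoxide F9 as both C4' epimers. Jacobsen hydrolytic kinetic resolution follows, using (S,S)-(salen)Co(OAc) (salen = N,N'-bis(3,5-di-tert-butylsalicylidene)cyclohexane-1,2-diamine dianion) and about half an equivalent of water. It should leave the (S)-configured epoxide F10 and turn the other epimer into the polar diol F11, which is removed by chromatography. Opening of F10 at its CH2 end with vinylMgBr and CuBr·SMe2 (cat.) in THF gives 10.

Further compounds
F1 | step 10 | 1-chloro-1-nitrosocyclohexane | O=NC1(Cl)CCCCC1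
F2 | step 10 | (1S)-1-{(3S,6S)-3-[(4S,15S)-4,15-bis[(tert-butyldimethylsilyl)oxy]hexadecyl]-2-(1-chlorocyclohexyl)-3,6-dihydro-2H-1,2-oxazin-6-yl}ethanol | C[C@H](O[Si](C)(C)C(C)(C)C)CCCCCCCCCC[C@H](O[Si](C)(C)C(C)(C)C)CCC[C@H]1C=C[C@H](ON1C2(Cl)CCCCC2)[C@H](C)O
F3 | step 10 | (1S)-1-{(3S,6S)-3-[(4S,15S)-4,15-bis[(tert-butyldimethylsilyl)oxy]hexadecyl]-3,6-dihydro-2H-1,2-oxazin-6-yl}ethanol hydrochloride | C[C@H](O[Si](C)(C)C(C)(C)C)CCCCCCCCCC[C@H](O[Si](C)(C)C(C)(C)C)CCC[C@H]1C=C[C@H](ON1)[C@H](C)O.Cl
F4 | step 13 | tert-butyl (3S,6S)-3-[(4S,15S)-4,15-bis[(tert-butyldimethylsilyl)oxy]hexadecyl]-6-[(1S)-1-hydroxyethyl]-1,2-oxazinane-2-carboxylate | C[C@H](O[Si](C)(C)C(C)(C)C)CCCCCCCCCC[C@H](O[Si](C)(C)C(C)(C)C)CCC[C@H]1CC[C@H](ON1C(=O)OC(C)(C)C)[C@H](C)O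
F5 | step 13 | tert-butyl (3S,6S)-6-acetyl-3-[(4S,15S)-4,15-bis[(tert-butyldimethylsilyl)oxy]hexadecyl]-1,2-oxazinane-2-carboxylate | C[C@H](O[Si](C)(C)C(C)(C)C)CCCCCCCCCC[C@H](O[Si](C)(C)C(C)(C)C)CCC[C@H]1CC[C@H](ON1C(=O)OC(C)(C)C)C(C)=O
F6 | step 13 | 1-{(3S,6S)-3-[(4S,15S)-4,15-dihydroxyhexadecyl]-1,2-oxazinan-6-yl}ethanone | C[C@H](O)CCCCCCCCCC[C@H](O)CCC[C@H]1CC[C@H](ON1)C(C)=O
F7 | step 13 | (3S,6S,10S,21S)-6-amino-3,10,21-trihydroxydocosan-2-one | C[C@H](O)CCCCCCCCCC[C@H](O)CCC[C@H](N)CC[C@H](O)C(C)=O
F8 | step 13 | (3S,6S)-6-[(4S,15S)-4,15-dihydroxyhexadecyl]-2-methyl-3,4,5,6-tetrahydropyridin-3-ol | C[C@H](O)CCCCCCCCCC[C@H](O)CCC[C@H]1CC[C@H](O)C(C)=N1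
F9 | step 4 | tert-butyl(dimethyl){[(2S)-12-(oxiran-2-yl)dodecan-2-yl]oxy}silane, both epoxide epimers | C[C@H](O[Si](C)(C)C(C)(C)C)CCCCCCCCCCC1CO1
F10 | step 4 | tert-butyl(dimethyl){[(2S)-12-[(2S)-oxiran-2-yl]dodecan-2-yl]oxy}silane | C[C@H](O[Si](C)(C)C(C)(C)C)CCCCCCCCCC[C@H]1CO1
F11 | step 4 | (2R,13S)-13-[(tert-butyldimethylsilyl)oxy]tetradecane-1,2-diol | C[C@H](O[Si](C)(C)C(C)(C)C)CCCCCCCCCC[C@@H](O)CO
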